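## Structural features

The target 58 is a 36-membered macrolactone whose ring holds C1–C35 and the ester oxygen on C35; C35 also carries an exocyclic hexan-2-yl group (C36 with its methyl and the n-butyl chain C37–C40). The only unsaturation is the (2Z)-3-methyl enoate C1–C3, and the saturated chain C4–C35 bears nine free secondary hydroxyls at C7, C9, C13, C17, C21, C25, C27, C29 and C33. With C35 and C36 this makes eleven stereocentres, of which only C35 and C36 are adjacent (anti). The 1,3-related pairs are C7/C9 syn, C25/C27 syn, C27/C29 anti and C33/C35 syn, whereas C9/C13, C13/C17, C17/C21, C21/C25 and C29/C33 are 1,5-related across three methylenes, so none of these can be set from its neighbour by substrate control. The fragile parts are the Z-enoate (isomerisation, conjugate addition) and the lactone, which can migrate to or contract onto a neighbouring hydroxyl under basic conditions. The real difficulty is to set the remote carbinols independently and to close the large ring without touching the Z alkene. The key step uses the fact that C16–C17(OH)–C18 is a glycidyl unit and that C15 and C19, two bonds from the carbinol, are plain methylenes that can be carried as 1,3-dithiane carbons, so that C13, C17 and C21 belong to three separate pieces.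

## Logic of the disconnections

58 is traced to 57 by masking all nine hydroxyls (seven O–Si bonds and the O7/O9 acetal). The reason is that the free polyol lactone would be exposed to acyl migration in every later operation. The forward step must therefore unmask under acidic, not basic, conditions.

57 is opened at the C3–C4 bond to give 55. This sp2–sp3 bond is far from every stereocentre and lets the Z geometry be brought in ready-made. The gain is an acyclic chain with a terminal alkene at one end and a β-iodoenoate at the other. The forward step needs a hydroboration that touches only the terminal alkene and a coupling fast enough at high dilution to outrun oligomerisation.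

55 is cut at the ester bond C1–O35 into 51 and 53, and 53 goes back to 52 by removing H and I from C2 and C3. This separates the whole stereochemical problem (51) from a four-carbon acid. The forward acylation must work on a hindered secondary alcohol without isomerising the iodoalkene.

51 is traced through 50 and 49 to 48 by cutting C4=C5 back to a C5 primary alcohol and re-masking O5 and O35 as triethylsilyl ethers. A terminal alkene cannot pass the desulfurisation, and an acetal at C5 could not be hydrolysed without losing silyl ethers, so C5 is carried as an alcohol. The forward sequence needs two silyl ethers of one lability to be removed beside seven more robust ones, and a primary alcohol to be oxidised beside a secondary one.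

48 is traced through 47 to 46 by turning the C15 and C19 methylenes back into dithiane carbons and freeing O17. This exposes the two acyl-anion sites on either side of the C16–C18 unit. The forward steps need a silylation of a hindered carbinol and a double C–S hydrogenolysis on a substrate that therefore contains no alkene, halide or benzyl group.

46 is cut at C15–C16 and C18–C19 into 13, 1 and 42. This divides the 36-carbon chain near its middle into two pieces of similar complexity and takes C17 from the chiral pool. The forward step needs the anion of 13 to open the epoxide of 1 before it displaces chloride, and the order of addition to be kept strictly.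

13 is cut at C14–C15 into 8 and 9, so the dithiane arrives by opening an epoxide made in the flask from the chlorohydrin; no Lewis-acid thioacetalisation is needed. 8 is cut at C10–C11 (as an alkene) into 6 and 2, 6 goes back to 3, which already holds C5–C10 with the syn C7/C9 diol as an acetonide, and 2 goes back to 1. The forward steps need a cross-metathesis between an allylic and a homoallylic alkene and a hydrogenation that spares C–Cl.

42 is cut at C19–C20 into 39 and 9 in the same way. 39 is cut at C23–C24 (as an alkene) into 35 and 37, with 37 coming from 36. 35 goes back to 32, whose chlorohydrin is the masked vinyl carbinol. The forward steps repeat the metathesis–hydrogenation–epoxide-opening triad and need C25 to be silylated before the C21 epoxide is generated.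

32 is cut at C30–C31 (as an alkene) into 29 and 18. This joins the C31–C40 piece to the C24–C30 triol unit by the same metathesis logic. The forward hydrogenation must also release O25 from its benzyl ether.

18 is cut at C28–C29 into 15 and 16, with the C27 carbinol traced to the ketone 17, and 15 is traced through 14 to 2. C25 (from 1) controls C29 by 1,5-induction and C29 then controls C27 by directed reduction, so one pool stereocentre sets the triol. The forward aldol must give the 1,5-anti adduct and the reduction the 1,3-anti diol.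

29 is cut at C32–C33 and at C34–C35 back to 25, by two allylations with an alkene cleavage between them, and 25 is cut at the C36–methyl bond back to 19 and 20. This reduces the C31–C40 piece to 19, a methyl group and two allyl units. The forward allylations must be reagent-controlled, because C35 has to be anti to C36, against the weak Felkin preference.

## Other disconnections considered

Alternative 1: The ring would be cut at C11–C12, drawn as an alkyne. In the forward sense the ester-linked diyne A1 would undergo ring-closing alkyne metathesis under the alkylidyne A4, of formula Mo(≡CC6H4OMe-4)(OSiPh3)3. The reaction would expel but-2-yne A3 and give the 36-membered cycloalkyne A2, which would then be saturated.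
- In its favour: the closure proceeds through metallacyclobutadienes, needs no base and does not engage alkenes, so the Z-enoate would pass the ring-forming event untouched; the site lies in a stereochemically silent stretch between C9 and C13.
- Against it here: the C11≡C12 alkyne must afterwards be reduced fully to CH2–CH2 beside the conjugated trisubstituted alkene, which is a real chemoselectivity problem. The two halves of A1 still contain all eleven stereocentres, so the cut does nothing for the 1,5-relationships.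
- Comparison: on structure it competes with the ring closure of the chosen plan (step 39), not with the chain-building key step. As a ring closure it is probably the better of the two, since alkyne metathesis at high dilution is less prone to oligomerisation and side reactions than a B-alkyl cross-coupling. On step economy the two are about equal: one extra saturation against the oxidation and methylenation that the chosen plan spends on its terminal alkene. It could not simply be grafted onto the chosen chain assembly, because alkynes would not survive Raney Ni.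

Alternative 2: The cut would be at C8–C9 and C13–C14. In the forward sense pentane-1,5-diol A5 would be allylated at both carbinol carbons with allyl acetate A6 under a chiral iridium transfer-hydrogenation catalyst, giving the C2-symmetric diene diol A7 with C9 and C13 set together.
- In its favour: two C–C bonds and two stereocentres would come from commodity chemicals in one catalytic step, without stoichiometric chiral material or protecting groups, and the double reaction would enhance the enantiomeric purity.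
- Against it here: the two allyl termini of A7 are equivalent, whereas the target needs one to become the C7 carbinol (syn to C9) with C5/C6 and the other to be cut to a C15 aldehyde. That costs a desymmetrisation and further steps, C7 remains to be set, and the dithiane would have to be made by thioacetalisation beside silyl ethers.
- Comparison: it addresses only the C9/C13 pair and would feed the same key step, so it is an alternative to steps 1–8 and not to the coupling. For those two stereocentres alone it is the better plan (one step against the six of steps 1–6). After desymmetrisation and installation of C7 the C5–C15 dithiane would probably need at least the eight steps used here, so overall it is at best equal. Mechanistically it is catalyst control where the chosen plan uses the chiral pool.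

Alternative 3: The cut would be at C21–C22 and C24–C25. In the forward sense hydroboration of the allenylboronate A8 with a pinene-derived dialkylborane would be followed in the same flask by two successive allylborations. The first would engage the C25 aldehyde A9 at low temperature and the second, on warming, the C21 aldehyde A10, giving the (E)-ene-1,5-anti-diol A11.
- In its favour: it is a three-component union that would form two C–C bonds and create both C21 and C25 in the coupling event; it joins a C25–C40 piece to a C1–C21 piece that already holds the enoate; and it needs neither sulfur nor Raney Ni.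
- Against it here: the C23=C24 alkene must be saturated beside the Z-enoate; both aldehydes are β-silyloxy aldehydes, no shorter to make than 13 and 42, and the second allylboration would consume a precious aldehyde under forcing conditions. A diol protection, ether cleavage at O35, ester hydrolysis and a macrolactonisation of a Z-enoic acid would follow.
- Comparison: in convergence it is the equal of the chosen plan. In stereochemical productivity it is the better, since it creates two stereocentres at the coupling where the chosen key step creates none. In steps after the coupling it is also the better (about six against nine). The chosen plan is the safer in stereochemical fidelity, because nothing is created at the coupling and each remote carbinol comes from an enantiopure C3 unit. It also uses a cheap linchpin, and both partners are made by the same three reaction types.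

Key step: step 31

Remark: locants C1–C40 used for the larger intermediates are those of the macrolide (C1 lactone carbonyl, ring oxygen on C35, C36 the methyl-bearing carbon).
Remark: alcohol 3 is assumed to be purchasable as the bulk statin side-chain intermediate; both enantiomers of epichlorohydrin are commodity chemicals.
Remark: with the C15 anion opening the epoxide of (R)-epichlorohydrin first and the C19 anion opening the re-formed epoxide second, C17 arrives with the configuration of the target. In the precursor design C5 is a primary triethylsilyl ether and not an acetal, O7/O9 are an acetonide, and both dithianes enter by epoxide opening.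

## Route

Step 1
Reactants: 1 (R)-epichlorohydrin
Product: 2 (2R)-1-chloropent-4-en-2-ol
Conditions: vinylMgBr, CuI (10 mol%), THF, −78 → −20 °C; aq. NH4Cl
Reagents that add atoms: vinylmagnesium bromide, C=C[Mg]Br
Why: Copper-catalysed Grignard opening of a terminal epoxide at its unsubstituted carbon (SN2); the stereocentre (later C13 and C25) is not touched and the chloride survives at low temperature.

Step 2
Reactants: 3 tert-butyl 2-[(4R,6S)-6-(hydroxymethyl)-2,2-dimethyl-1,3-dioxan-4-yl]acetate
Product: 4 tert-butyl 2-[(4R,6S)-6-formyl-2,2-dimethyl-1,3-dioxan-4-yl]acetate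
Conditions: TEMPO (10 mol%), PhI(OAc)2, CH2Cl2, rt
Reagents that add atoms: none
Why: Oxoammonium (TEMPO) oxidation of a primary alcohol under nearly neutral conditions, which should keep the α-alkoxy centre (C9) and the cis-acetonide intact.

Step 3
Reactants: 4 tert-butyl 2-[(4R,6S)-6-formyl-2,2-dimethyl-1,3-dioxan-4-yl]acetate
Product: 5 tert-butyl 2-[(4R,6S)-6-ethenyl-2,2-dimethyl-1,3-dioxan-4-yl]acetate
Conditions: Ph3PCH3Br, KN(SiMe3)2, THF, −78 → 0 °C
Reagents that add atoms: methyltriphenylphosphonium bromide, C[P+](c1ccccc1)(c1ccccc1)c1ccccc1.[Br-]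
Why: Wittig methylenation; at −78 °C the unstabilised ylide adds to the aldehyde faster than it enolises it, and the tert-butyl ester is inert.

Step 4
Reactants: 5 tert-butyl 2-[(4R,6S)-6-ethenyl-2,2-dimethyl-1,3-dioxan-4-yl]acetate
Product: 6 2-[(4S,6S)-6-ethenyl-2,2-dimethyl-1,3-dioxan-4-yl]ethan-1-ol
Conditions: LiAlH4, THF, 0 °C → rt
Reagents that add atoms: none
Why: Hydride reduction of the ester to the primary alcohol (the later C5–OH), needed before any organolithium step; alkene and acetonide are inert.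

Step 5
Reactants: 6 2-[(4S,6S)-6-ethenyl-2,2-dimethyl-1,3-dioxan-4-yl]ethan-1-ol; 2 (2R)-1-chloropent-4-en-2-ol (3 equiv)
Product: 7 (2R,4E)-1-chloro-5-[(4S,6S)-6-(2-hydroxyethyl)-2,2-dimethyl-1,3-dioxan-4-yl]pent-4-en-2-ol
Conditions: RuCl2(H2IMes)(=CH-C6H4-2-OiPr) (Hoveyda–Grubbs second-generation catalyst, 5 mol%), CH2Cl2, 40 °C
Reagents that add atoms: none
Why: Olefin cross-metathesis between an allylic acetal-type alkene, slow to homodimerise, and an excess of a homoallylic alcohol; loss of ethylene drives it and the E/Z ratio is irrelevant because the C10=C11 alkene is saturated next.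

Step 6
Reactants: 7 (2R,4E)-1-chloro-5-[(4S,6S)-6-(2-hydroxyethyl)-2,2-dimethyl-1,3-dioxan-4-yl]pent-4-en-2-ol
Product: 8 (2R)-1-chloro-5-[(4R,6S)-6-(2-hydroxyethyl)-2,2-dimethyl-1,3-dioxan-4-yl]pentan-2-ol
Conditions: H2 (1 atm), Pt/C, EtOAc, rt
Reagents that add atoms: none
Why: Heterogeneous hydrogenation of a 1,2-disubstituted alkene; platinum in a neutral solvent should saturate it without hydrogenolysis of the allylic C–O bond or the primary chloride.

Step 7
Reactants: 8 (2R)-1-chloro-5-[(4R,6S)-6-(2-hydroxyethyl)-2,2-dimethyl-1,3-dioxan-4-yl]pentan-2-ol; 9 1,3-dithiane (5 equiv)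
Product: 11 (2R)-1-(1,3-dithian-2-yl)-5-[(4R,6S)-6-(2-hydroxyethyl)-2,2-dimethyl-1,3-dioxan-4-yl]pentan-2-ol, via epoxide 10 (not isolated)
Conditions: 9, n-BuLi (4.8 equiv), THF, −30 °C; then 8, −30 °C → rt
Reagents that add atoms: none
Why: Lithiated 9 first deprotonates both hydroxyls, the C13 alkoxide closes onto CH2Cl (3-exo-tet) to the terminal epoxide 10, and a further equivalent opens it at C14 by SN2 attack on the unsubstituted carbon. C13 is never touched, and a direct displacement of chloride would give the same product.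

Step 8
Reactants: 11 (2R)-1-(1,3-dithian-2-yl)-5-[(4R,6S)-6-(2-hydroxyethyl)-2,2-dimethyl-1,3-dioxan-4-yl]pentan-2-ol
Product: 13 C5–C15 dithiane (5-OTES, 13-OTBS, 7,9-acetonide), via monosilyl ether 12 (not isolated)
Conditions: TESCl (1.05 equiv), imidazole, CH2Cl2, −78 → −30 °C; then 2,6-lutidine, TBSOTf, −78 → 0 °C
Reagents that add atoms: chlorotriethylsilane, CC[Si](CC)(CC)Cl; tert-butyldimethylsilyl triflate, CC(C)(C)[Si](C)(C)OS(=O)(=O)C(F)(F)F
Why: Sequential silylation in one flask: the chlorosilane takes the primary hydroxyl at low temperature and the triflate then caps the hindered secondary one. O5 thus receives the same labile group as O35 so that both can be removed together later.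

Step 9
Reactants: 2 (2R)-1-chloropent-4-en-2-ol
Product: 14 {[(2R)-1-chloropent-4-en-2-yl]oxymethyl}benzene
Conditions: BnOC(=NH)CCl3, TfOH (5 mol%), CH2Cl2/cyclohexane, 0 °C → rt
Reagents that add atoms: benzyl 2,2,2-trichloroacetimidate, ClC(Cl)(Cl)C(=N)OCc1ccccc1
Why: Acid-catalysed benzylation with the trichloroacetimidate; it avoids base, which would close the chlorohydrin to the epoxide.

Step 10
Reactants: 14 {[(2R)-1-chloropent-4-en-2-yl]oxymethyl}benzene
Product: 15 (4R)-4-(benzyloxy)-5-chloropentan-2-one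
Conditions: PdCl2 (10 mol%), CuCl, O2 (1 atm), DMF/H2O (7:1), rt
Reagents that add atoms: water, O
Why: Wacker oxidation of a terminal alkene (Markovnikov hydroxypalladation, β-hydride elimination); homoallylic ethers are standard substrates and give the methyl ketone.

Step 11
Reactants: 15 (4R)-4-(benzyloxy)-5-chloropentan-2-one; 16 acrolein
Product: 17 (3R,7R)-7-(benzyloxy)-8-chloro-3-hydroxyoct-1-en-5-one
Conditions: (c-C6H11)2BCl, Et3N, Et2O, −78 → 0 °C; 16, −78 °C; MeOH, pH 7 buffer, H2O2
Reagents that add atoms: none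
Why: Boron aldol reaction of the kinetic (methyl-side) enolate; the β-benzyloxy group directs 1,5-anti addition, so the new carbinol C29 should be set anti to C25 (1,5-anti induction of β-alkoxy methyl ketones), and acrolein reacts by 1,2-addition only.

Step 12
Reactants: 17 (3R,7R)-7-(benzyloxy)-8-chloro-3-hydroxyoct-1-en-5-one
Product: 18 (3R,5R,7R)-7-(benzyloxy)-8-chlorooct-1-ene-3,5-diol
Conditions: Me4NBH(OAc)3, MeCN/AcOH (1:1), −25 °C
Reagents that add atoms: none
Why: Evans–Saksena reduction: the C29 hydroxyl binds the triacetoxyborohydride and delivers hydride through a chair transition state to give the 1,3-anti diol. With C25/C29 anti this makes C25/C27 syn, as the target requires.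

Step 13
Reactants: 19 hexanoic acid; 20 (4S)-4-benzyl-1,3-oxazolidin-2-one
Product: 22 (4S)-4-benzyl-3-hexanoyl-1,3-oxazolidin-2-one, via mixed anhydride 21 (not isolated)
Conditions: t-BuCOCl, Et3N, THF, −20 °C; then LiCl, 20, −20 °C → rt
Reagents that add atoms: none
Why: N-Acylation of the oxazolidinone by the pivalic mixed anhydride with LiCl activation; the hindered pivaloyl carbonyl is not attacked.

Step 14
Reactants: 22 (4S)-4-benzyl-3-hexanoyl-1,3-oxazolidin-2-one
Product: 23 (4S)-4-benzyl-3-[(2S)-2-methylhexanoyl]-1,3-oxazolidin-2-one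
Conditions: NaN(SiMe3)2, THF, −78 °C; MeI, −78 °C
Reagents that add atoms: iodomethane, CI
Why: Evans alkylation: the chelated sodium Z-enolate is methylated on the face opposite the benzyl group, which sets the (S) centre that becomes C36.

Step 15
Reactants: 23 (4S)-4-benzyl-3-[(2S)-2-methylhexanoyl]-1,3-oxazolidin-2-one
Product: 24 (2S)-2-methylhexan-1-ol
Conditions: LiBH4, MeOH (1 equiv), Et2O, 0 °C
Reagents that add atoms: none
Why: Reductive removal of the auxiliary at the exocyclic carbonyl; no enolisable intermediate is formed, so the α-centre is retained and the auxiliary is recovered.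

Step 16
Reactants: 24 (2S)-2-methylhexan-1-ol
Product: 25 (2S)-2-methylhexanal
Conditions: TEMPO (10 mol%), PhI(OAc)2, CH2Cl2, rt; washed, concentrated cold, used at once
Reagents that add atoms: none
Why: TEMPO oxidation under non-basic conditions; the volatile, epimerisable aldehyde is carried on crude.

Step 17
Reactants: 25 (2S)-2-methylhexanal
Product: 26 (4R,5S)-5-methylnon-1-en-4-ol
Conditions: (+)-Ipc2BOMe, allylMgBr, Et2O, 0 °C → rt; then 25, −78 °C; NaOH, H2O2
Reagents that add atoms: allylmagnesium bromide, C=CC[Mg]Br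
Why: Brown allylboration through a chair six-membered transition state; the reagent derived from (−)-α-pinene should deliver allyl to the Re face and override the weak Felkin bias of the α-methyl aldehyde, giving the 35R carbinol anti to the C36 methyl.

Step 18
Reactants: 26 (4R,5S)-5-methylnon-1-en-4-ol
Product: 27 triethyl{[(4R,5S)-5-methylnon-1-en-4-yl]oxy}silane
Conditions: TESCl, imidazole, DMF, 0 °C → rt
Reagents that add atoms: chlorotriethylsilane, CC[Si](CC)(CC)Cl
Why: Standard silylation; a triethylsilyl ether on O35 can later be removed beside secondary tert-butyldimethylsilyl ethers.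

Step 19
Reactants: 27 triethyl{[(4R,5S)-5-methylnon-1-en-4-yl]oxy}silane
Product: 28 (3R,4S)-4-methyl-3-[(triethylsilyl)oxy]octanal
Conditions: O3, CH2Cl2, −78 °C; PPh3, −78 °C → rt
Reagents that add atoms: ozone, [O-][O+]=O
Why: Ozonolysis with reductive work-up cleaves the terminal alkene to the C33 aldehyde; the silyl ether is inert.

Step 20
Reactants: 28 (3R,4S)-4-methyl-3-[(triethylsilyl)oxy]octanal
Product: 29 (4R,6R,7S)-7-methyl-6-[(triethylsilyl)oxy]undec-1-en-4-ol
Conditions: (+)-Ipc2BOMe, allylMgBr, Et2O, 0 °C → rt; then 28, −78 °C; NaOH, H2O2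
Reagents that add atoms: allylmagnesium bromide, C=CC[Mg]Br
Why: Second Brown allylboration, again by Re-face delivery under reagent control, should set C33 (R), 1,3-syn to O35; β-silyloxy aldehydes show little bias of their own towards allylboranes.

Step 21
Reactants: 29 (4R,6R,7S)-7-methyl-6-[(triethylsilyl)oxy]undec-1-en-4-ol; 18 (3R,5R,7R)-7-(benzyloxy)-8-chlorooct-1-ene-3,5-diol (2 equiv)
Product: 30 (2R,4R,6R,7E,10R,12R,13S)-2-(benzyloxy)-1-chloro-13-methyl-12-[(triethylsilyl)oxy]heptadec-7-ene-4,6,10-triol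
Conditions: RuCl2(H2IMes)(=CH-C6H4-2-OiPr) (10 mol%), 1,4-benzoquinone (10 mol%), CH2Cl2, 40 °C
Reagents that add atoms: none
Why: Cross-metathesis of a homoallylic alcohol with an excess of a free allylic alcohol, which is a better partner than its silyl ether; benzoquinone suppresses isomerisation of the allylic alcohol by Ru–H species.

Step 22
Reactants: 30 (2R,4R,6R,7E,10R,12R,13S)-2-(benzyloxy)-1-chloro-13-methyl-12-[(triethylsilyl)oxy]heptadec-7-ene-4,6,10-triol
Product: 31 (2R,4S,6R,7E,10R,12R,13S)-2-(benzyloxy)-4,6,10-tris[(tert-butyldimethylsilyl)oxy]-1-chloro-13-methyl-12-[(triethylsilyl)oxy]heptadec-7-ene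
Conditions: TBSOTf, 2,6-lutidine, CH2Cl2, −78 → 0 °C
Reagents that add atoms: tert-butyldimethylsilyl triflate, CC(C)(C)[Si](C)(C)OS(=O)(=O)C(F)(F)F
Why: Exhaustive silylation of the three secondary hydroxyls (O27, O29, O33) with the silyl triflate; benzyl ether, chloride and the triethylsilyl ether are inert.

Step 23
Reactants: 31 (2R,4S,6R,7E,10R,12R,13S)-2-(benzyloxy)-4,6,10-tris[(tert-butyldimethylsilyl)oxy]-1-chloro-13-methyl-12-[(triethylsilyl)oxy]heptadec-7-ene
Product: 32 (2R,4S,6S,10R,12R,13S)-4,6,10-tris[(tert-butyldimethylsilyl)oxy]-1-chloro-13-methyl-12-[(triethylsilyl)oxy]heptadecan-2-ol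
Conditions: H2 (1 atm), Pd/C, EtOAc, rt
Reagents that add atoms: none
Why: One hydrogenation saturates C30=C31 and hydrogenolyses the benzyl ether, which uncovers the C25 hydroxyl next to CH2Cl; silyl ethers and the primary chloride should survive in neutral ethyl acetate.

Step 24
Reactants: 32 (2R,4S,6S,10R,12R,13S)-4,6,10-tris[(tert-butyldimethylsilyl)oxy]-1-chloro-13-methyl-12-[(triethylsilyl)oxy]heptadecan-2-ol
Product: 34 (3R,5S,7S,11R,13R,14S)-5,7,11-tris[(tert-butyldimethylsilyl)oxy]-14-methyl-13-[(triethylsilyl)oxy]octadec-1-en-3-ol, via epoxide 33 (not isolated)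
Conditions: Me3SI, n-BuLi, THF, −10 °C; then 32, −10 °C → rt
Reagents that add atoms: trimethylsulfonium iodide, C[S+](C)C.[I-]
Why: Excess dimethylsulfonium methylide deprotonates the chlorohydrin, which closes to epoxide 33; the ylide opens it at C24 and the sulfonium salt eliminates Me2S to the allylic alkoxide (one-carbon homologation of a terminal epoxide to an allylic alcohol). C25 is not touched, and the lithium counter-ion at low temperature should keep a 1,3 silyl shift slower than the closure.

Step 25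
Reactants: 34 (3R,5S,7S,11R,13R,14S)-5,7,11-tris[(tert-butyldimethylsilyl)oxy]-14-methyl-13-[(triethylsilyl)oxy]octadec-1-en-3-ol
Product: 35 (3R,5R,7S,11R,13R,14S)-3,5,7,11-tetrakis[(tert-butyldimethylsilyl)oxy]-14-methyl-13-[(triethylsilyl)oxy]octadec-1-ene
Conditions: TBSOTf, 2,6-lutidine, CH2Cl2, −78 → 0 °C
Reagents that add atoms: tert-butyldimethylsilyl triflate, CC(C)(C)[Si](C)(C)OS(=O)(=O)C(F)(F)F
Why: Silylation of O25 before the C21 epoxide is generated, so that no 1,5-hydroxy epoxide can cyclise to a tetrahydropyran; any O27→O25 silyl-shifted isomer from step 24 converges on the same product.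

Step 26
Reactants: 36 (S)-epichlorohydrin
Product: 37 (2S)-1-chloropent-4-en-2-ol
Conditions: vinylMgBr, CuI (10 mol%), THF, −78 → −20 °C; aq. NH4Cl
Reagents that add atoms: vinylmagnesium bromide, C=C[Mg]Br
Why: Same copper-catalysed epoxide opening as in step 1, in the enantiomeric series required for C21.

Step 27
Reactants: 35 (3R,5R,7S,11R,13R,14S)-3,5,7,11-tetrakis[(tert-butyldimethylsilyl)oxy]-14-methyl-13-[(triethylsilyl)oxy]octadec-1-ene; 37 (2S)-1-chloropent-4-en-2-ol (5 equiv)
Product: 38 (2S,4E,6R,8R,10S,14R,16R,17S)-6,8,10,14-tetrakis[(tert-butyldimethylsilyl)oxy]-1-chloro-17-methyl-16-[(triethylsilyl)oxy]henicos-4-en-2-ol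
Conditions: RuCl2(H2IMes)(=CH-C6H4-2-OiPr) (10 mol%), CH2Cl2, 40 °C
Reagents that add atoms: none
Why: Cross-metathesis of a hindered allylic silyl ether, which does not homodimerise, with a large excess of the cheap homoallylic alcohol, whose homodimer re-enters by secondary metathesis; the geometry of C23=C24 is irrelevant.

Step 28
Reactants: 38 (2S,4E,6R,8R,10S,14R,16R,17S)-6,8,10,14-tetrakis[(tert-butyldimethylsilyl)oxy]-1-chloro-17-methyl-16-[(triethylsilyl)oxy]henicos-4-en-2-ol
Product: 39 (2S,6S,8S,10S,14R,16R,17S)-6,8,10,14-tetrakis[(tert-butyldimethylsilyl)oxy]-1-chloro-17-methyl-16-[(triethylsilyl)oxy]henicosan-2-ol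
Conditions: H2 (1 atm), Pt/C, EtOAc, rt
Reagents that add atoms: none
Why: Hydrogenation of the disubstituted alkene over platinum, chosen to spare the allylic C–O bond and the chloride.

Step 29
Reactants: 39 (2S,6S,8S,10S,14R,16R,17S)-6,8,10,14-tetrakis[(tert-butyldimethylsilyl)oxy]-1-chloro-17-methyl-16-[(triethylsilyl)oxy]henicosan-2-ol; 9 1,3-dithiane (4 equiv)
Product: 41 (2S,6S,8S,10S,14R,16R,17S)-1-(1,3-dithian-2-yl)-6,8,10,14-tetrakis[(tert-butyldimethylsilyl)oxy]-17-methyl-16-[(triethylsilyl)oxy]henicosan-2-ol, via epoxide 40 (not isolated)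
Conditions: 9, n-BuLi (3.8 equiv), THF, −30 °C; then 39, −30 °C → rt
Reagents that add atoms: none
Why: As in step 7: alkoxide closure to the terminal epoxide 40 and SN2 opening at C20 by lithiated 9; C21 keeps its configuration, and the C25 silyl ether is too remote for a silyl shift.

Step 30
Reactants: 41 (2S,6S,8S,10S,14R,16R,17S)-1-(1,3-dithian-2-yl)-6,8,10,14-tetrakis[(tert-butyldimethylsilyl)oxy]-17-methyl-16-[(triethylsilyl)oxy]henicosan-2-ol
Product: 42 C19–C40 dithiane (21,25,27,29,33-penta-OTBS, 35-OTES)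
Conditions: TBSOTf, 2,6-lutidine, CH2Cl2, −78 → 0 °C
Reagents that add atoms: tert-butyldimethylsilyl triflate, CC(C)(C)[Si](C)(C)OS(=O)(=O)C(F)(F)F
Why: Silylation of the C21 hydroxyl; the dithiane C–H and the other silyl ethers are unaffected.

Step 31
Reactants: 13 C5–C15 dithiane (5-OTES, 13-OTBS, 7,9-acetonide); 1 (R)-epichlorohydrin; 42 C19–C40 dithiane (21,25,27,29,33-penta-OTBS, 35-OTES)
Product: 46 C5–C40 15,19-bis-dithiane with free 17-hydroxyl, via lithiated dithiane 43 (not isolated), via epoxide 44 (not isolated), via lithiated dithiane 45 (not isolated)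
Conditions: 13 (1.15 equiv), t-BuLi, THF/HMPA (10:1), −78 °C; 1 (1.1 equiv), −78 → 0 °C; recooled and added to 45 [from 42 (1.0 equiv), t-BuLi, THF/HMPA, −78 °C]; −78 → −20 °C; aq. NH4Cl
Reagents that add atoms: none
Why: Deprotonation of 13 at C15 gives the sulfur-stabilised carbanion 43, which at −78 °C attacks the unsubstituted epoxide carbon of 1 by SN2 far faster than it displaces the primary chloride, so the first new bond is C15–C16. On warming, the lithium alkoxide displaces chloride intramolecularly and regenerates an epoxide on the other side of the untouched carbinol carbon, giving 44, whose C15 is now quaternary and cannot be deprotonated again. The second carbanion 45, made in the same way from 42, opens 44 at its terminal carbon C18 by SN2, forming C18–C19 and leaving the C17 alkoxide, which is protonated on work-up. The closest known reaction type is the one-flask union of two lithiated 1,3-dithianes with epichlorohydrin as a bis-electrophile (dithiane linchpin coupling). No ring of the product is formed; the only closure is the transient 3-exo-tet formation of the epoxide. No stereocentre is created: C17 is carried over from 1, and its sense relative to the two chains is fixed only by which anion is added first. The step needs chemoselectivity (epoxide before chloride for the first anion), regioselectivity (terminal carbon in both openings) and clean sequencing; these should be secured by the low temperature and lithium assistance of the first opening, by the steric bias of monosubstituted epoxides, and by consuming 43 before 45 is introduced. The silyl ethers and the acetonide are inert to the anions, no leaving group stands next to either carbanion, and the O13 and O21 silyl groups should stay on oxygen because the dithiane-stabilised anion is the favoured side of any 1,4 silyl-transfer equilibrium.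

Step 32
Reactants: 46 C5–C40 15,19-bis-dithiane with free 17-hydroxyl
Product: 47 C5–C40 15,19-bis-dithiane, 17-OTBS
Conditions: TBSOTf, 2,6-lutidine, CH2Cl2, −78 → 0 °C
Reagents that add atoms: tert-butyldimethylsilyl triflate, CC(C)(C)[Si](C)(C)OS(=O)(=O)C(F)(F)F
Why: The carbinol between two dithianes is hindered and needs the silyl triflate; O17 must be masked so that O35 is later the only free hydroxyl.

Step 33
Reactants: 47 C5–C40 15,19-bis-dithiane, 17-OTBS
Product: 48 C5–C40 chain (5,35-bis-OTES, 13,17,21,25,27,29,33-hepta-OTBS, 7,9-acetonide)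
Conditions: Raney Ni (W-2), EtOH, rt → 45 °C
Reagents that add atoms: none
Why: Reductive desulfurisation turns both dithiane carbons into methylenes; the substrate holds no alkene, halide or benzyl group, and silyl ethers and acetonide are stable. Premature loss of a triethylsilyl group would be harmless, since both are removed next.

Step 34
Reactants: 48 C5–C40 chain (5,35-bis-OTES, 13,17,21,25,27,29,33-hepta-OTBS, 7,9-acetonide)
Product: 49 C5–C40 5,35-diol (13,17,21,25,27,29,33-hepta-OTBS, 7,9-acetonide)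
Conditions: HF·pyridine, pyridine, THF, 0 °C
Reagents that add atoms: none
Why: Buffered HF·pyridine cleaves triethylsilyl ethers (primary O5, secondary O35) much faster than secondary tert-butyldimethylsilyl ethers and leaves the acetonide.

Step 35
Reactants: 49 C5–C40 5,35-diol (13,17,21,25,27,29,33-hepta-OTBS, 7,9-acetonide)
Product: 50 C5 aldehyde with free 35-hydroxyl
Conditions: TEMPO (20 mol%), PhI(OAc)2, CH2Cl2, rt
Reagents that add atoms: none
Why: The oxoammonium oxidant reacts with primary alcohols far faster than with a hindered secondary one, so only C5 should be oxidised.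

Step 36
Reactants: 50 C5 aldehyde with free 35-hydroxyl
Product: 51 C4–C40 terminal alkene with free 35-hydroxyl
Conditions: Ph3PCH3Br, KN(SiMe3)2 (excess), THF, −78 → 0 °C
Reagents that add atoms: methyltriphenylphosphonium bromide, C[P+](c1ccccc1)(c1ccccc1)c1ccccc1.[Br-]
Why: Wittig methylenation adds C4; one equivalent of ylide is spent on the O35 proton, and the low temperature should prevent β-elimination of the acetonide oxygen at C7.

Step 37
Reactants: 52 but-2-ynoic acid
Product: 53 (2Z)-3-iodobut-2-enoic acid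
Conditions: NaI, AcOH, 115 °C
Reagents that add atoms: sodium iodide, [Na+].[I-]
Why: Conjugate addition of iodide to the ynoic acid with anti protonation gives the Z iodoalkene.

Step 38
Reactants: 51 C4–C40 terminal alkene with free 35-hydroxyl; 53 (2Z)-3-iodobut-2-enoic acid
Product: 55 C4–C40 alkene O35-[(2Z)-3-iodobut-2-enoate], via mixed anhydride 54 (not isolated)
Conditions: 2,4,6-Cl3C6H2COCl, Et3N, THF, rt; then 51, DMAP, toluene, rt
Reagents that add atoms: none
Why: Yamaguchi esterification: the mixed anhydride 54 acylates the hindered but only free hydroxyl under DMAP catalysis at room temperature, conditions under which the Z-iodoalkene should keep its geometry.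

Step 39
Reactants: 55 C4–C40 alkene O35-[(2Z)-3-iodobut-2-enoate]
Product: 57 protected macrolactone (13,17,21,25,27,29,33-hepta-OTBS, 7,9-acetonide), via alkylborane 56 (not isolated)
Conditions: 9-BBN-H, THF, rt; then slow addition to Pd(dppf)Cl2 (20 mol%), AsPh3, Cs2CO3, DMF/THF/H2O, 45 °C, final 1 mM
Reagents that add atoms: none
Why: 9-BBN-H adds only to the terminal alkene, placing boron on C4. The base-activated B-alkyl borane 56 then transmetalates to the alkenylpalladium iodide formed by oxidative addition of zerovalent palladium into C3–I, and reductive elimination closes the 36-membered ring with retention of the Z geometry (intramolecular B-alkyl Suzuki–Miyaura coupling at high dilution).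

Step 40
Reactants: 57 protected macrolactone (13,17,21,25,27,29,33-hepta-OTBS, 7,9-acetonide)
Product: 58 target macrolide
Conditions: 48% aq. HF, MeCN/THF, 0 °C → rt
Reagents that add atoms: none
Why: Aqueous HF cleaves the seven silyl ethers and hydrolyses the acetonide in one operation; the acidic medium avoids the base-induced acyl migration to which the polyol lactone is prone.

## Compound list

1 | (R)-epichlorohydrin [(2R)-2-(chloromethyl)oxirane] | ClC[C@H]1CO1 | starting material
2 | (2R)-1-chloropent-4-en-2-ol | ClC[C@H](O)CC=C | intermediate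
3 | tert-butyl 2-[(4R,6S)-6-(hydroxymethyl)-2,2-dimethyl-1,3-dioxan-4-yl]acetate | OC[C@@H]1C[C@H](CC(=O)OC(C)(C)C)OC(C)(C)O1 | starting material
4 | tert-butyl 2-[(4R,6S)-6-formyl-2,2-dimethyl-1,3-dioxan-4-yl]acetate | O=C[C@@H]1C[C@H](CC(=O)OC(C)(C)C)OC(C)(C)O1 | intermediate
5 | tert-butyl 2-[(4R,6S)-6-ethenyl-2,2-dimethyl-1,3-dioxan-4-yl]acetate | C=C[C@@H]1C[C@H](CC(=O)OC(C)(C)C)OC(C)(C)O1 | intermediate
6 | 2-[(4S,6S)-6-ethenyl-2,2-dimethyl-1,3-dioxan-4-yl]ethan-1-ol | C=C[C@@H]1C[C@H](CCO)OC(C)(C)O1 | intermediate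
7 | (2R,4E)-1-chloro-5-[(4S,6S)-6-(2-hydroxyethyl)-2,2-dimethyl-1,3-dioxan-4-yl]pent-4-en-2-ol | ClC[C@H](O)C/C=C/[C@@H]1C[C@H](CCO)OC(C)(C)O1 | intermediate
8 | (2R)-1-chloro-5-[(4R,6S)-6-(2-hydroxyethyl)-2,2-dimethyl-1,3-dioxan-4-yl]pentan-2-ol | ClC[C@H](O)CCC[C@@H]1C[C@H](CCO)OC(C)(C)O1 | intermediate
9 | 1,3-dithiane | C1CSCSC1 | starting material
10 | 2-[(4S,6R)-2,2-dimethyl-6-{3-[(2R)-oxiran-2-yl]propyl}-1,3-dioxan-4-yl]ethan-1-ol (present as its lithium alkoxide) | C1O[C@@H]1CCC[C@@H]1C[C@H](CCO)OC(C)(C)O1 | intermediate (not isolated)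
11 | (2R)-1-(1,3-dithian-2-yl)-5-[(4R,6S)-6-(2-hydroxyethyl)-2,2-dimethyl-1,3-dioxan-4-yl]pentan-2-ol | S1CCCSC1C[C@H](O)CCC[C@@H]1C[C@H](CCO)OC(C)(C)O1 | intermediate
12 | (2R)-1-(1,3-dithian-2-yl)-5-[(4R,6S)-2,2-dimethyl-6-{2-[(triethylsilyl)oxy]ethyl}-1,3-dioxan-4-yl]pentan-2-ol | S1CCCSC1C[C@H](O)CCC[C@@H]1C[C@H](CCO[Si](CC)(CC)CC)OC(C)(C)O1 | intermediate (not isolated)
13 | C5–C15 dithiane: 2-[(2R)-2-[(tert-butyldimethylsilyl)oxy]-5-[(4R,6S)-2,2-dimethyl-6-{2-[(triethylsilyl)oxy]ethyl}-1,3-dioxan-4-yl]pentyl]-1,3-dithiane (7S,9R,13R) | S1CCCSC1C[C@H](O[Si](C)(C)C(C)(C)C)CCC[C@@H]1C[C@H](CCO[Si](CC)(CC)CC)OC(C)(C)O1 | intermediate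
14 | {[(2R)-1-chloropent-4-en-2-yl]oxymethyl}benzene | ClC[C@H](OCc1ccccc1)CC=C | intermediate
15 | (4R)-4-(benzyloxy)-5-chloropentan-2-one | ClC[C@H](OCc1ccccc1)CC(C)=O | intermediate
16 | acrolein (prop-2-enal) | C=CC=O | starting material
17 | (3R,7R)-7-(benzyloxy)-8-chloro-3-hydroxyoct-1-en-5-one | C=C[C@H](O)CC(=O)C[C@@H](OCc1ccccc1)CCl | intermediate
18 | (3R,5R,7R)-7-(benzyloxy)-8-chlorooct-1-ene-3,5-diol | C=C[C@H](O)C[C@@H](O)C[C@@H](OCc1ccccc1)CCl | intermediate
19 | hexanoic acid | CCCCCC(=O)O | starting material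
20 | (4S)-4-benzyl-1,3-oxazolidin-2-one | O=C1N[C@@H](Cc2ccccc2)CO1 | starting material
21 | hexanoic pivalic anhydride | CCCCCC(=O)OC(=O)C(C)(C)C | intermediate (not isolated)
22 | (4S)-4-benzyl-3-hexanoyl-1,3-oxazolidin-2-one | CCCCCC(=O)N1[C@@H](Cc2ccccc2)COC1=O | intermediate
23 | (4S)-4-benzyl-3-[(2S)-2-methylhexanoyl]-1,3-oxazolidin-2-one | CCCC[C@H](C)C(=O)N1[C@@H](Cc2ccccc2)COC1=O | intermediate
24 | (2S)-2-methylhexan-1-ol | CCCC[C@H](C)CO | intermediate
25 | (2S)-2-methylhexanal | CCCC[C@H](C)C=O | intermediate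
26 | (4R,5S)-5-methylnon-1-en-4-ol | CCCC[C@H](C)[C@H](O)CC=C | intermediate
27 | triethyl{[(4R,5S)-5-methylnon-1-en-4-yl]oxy}silane | CCCC[C@H](C)[C@H](O[Si](CC)(CC)CC)CC=C | intermediate
28 | (3R,4S)-4-methyl-3-[(triethylsilyl)oxy]octanal | CCCC[C@H](C)[C@H](O[Si](CC)(CC)CC)CC=O | intermediate
29 | (4R,6R,7S)-7-methyl-6-[(triethylsilyl)oxy]undec-1-en-4-ol | CCCC[C@H](C)[C@H](O[Si](CC)(CC)CC)C[C@H](O)CC=C | intermediate
30 | (2R,4R,6R,7E,10R,12R,13S)-2-(benzyloxy)-1-chloro-13-methyl-12-[(triethylsilyl)oxy]heptadec-7-ene-4,6,10-triol (C24–C40) | CCCC[C@H](C)[C@H](O[Si](CC)(CC)CC)C[C@H](O)C/C=C/[C@H](O)C[C@@H](O)C[C@@H](OCc1ccccc1)CCl | intermediate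
31 | (2R,4S,6R,7E,10R,12R,13S)-2-(benzyloxy)-4,6,10-tris[(tert-butyldimethylsilyl)oxy]-1-chloro-13-methyl-12-[(triethylsilyl)oxy]heptadec-7-ene | CCCC[C@H](C)[C@H](O[Si](CC)(CC)CC)C[C@H](O[Si](C)(C)C(C)(C)C)C/C=C/[C@H](O[Si](C)(C)C(C)(C)C)C[C@@H](O[Si](C)(C)C(C)(C)C)C[C@@H](OCc1ccccc1)CCl | intermediate
32 | (2R,4S,6S,10R,12R,13S)-4,6,10-tris[(tert-butyldimethylsilyl)oxy]-1-chloro-13-methyl-12-[(triethylsilyl)oxy]heptadecan-2-ol | CCCC[C@H](C)[C@H](O[Si](CC)(CC)CC)C[C@H](O[Si](C)(C)C(C)(C)C)CCC[C@H](O[Si](C)(C)C(C)(C)C)C[C@@H](O[Si](C)(C)C(C)(C)C)C[C@@H](O)CCl | intermediate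
33 | (2R)-2-{(2S,4S,8R,10R,11S)-2,4,8-tris[(tert-butyldimethylsilyl)oxy]-11-methyl-10-[(triethylsilyl)oxy]pentadecyl}oxirane | CCCC[C@H](C)[C@H](O[Si](CC)(CC)CC)C[C@H](O[Si](C)(C)C(C)(C)C)CCC[C@H](O[Si](C)(C)C(C)(C)C)C[C@@H](O[Si](C)(C)C(C)(C)C)C[C@@H]1CO1 | intermediate (not isolated)
34 | (3R,5S,7S,11R,13R,14S)-5,7,11-tris[(tert-butyldimethylsilyl)oxy]-14-methyl-13-[(triethylsilyl)oxy]octadec-1-en-3-ol | CCCC[C@H](C)[C@H](O[Si](CC)(CC)CC)C[C@H](O[Si](C)(C)C(C)(C)C)CCC[C@H](O[Si](C)(C)C(C)(C)C)C[C@@H](O[Si](C)(C)C(C)(C)C)C[C@@H](O)C=C | intermediate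
35 | (3R,5R,7S,11R,13R,14S)-3,5,7,11-tetrakis[(tert-butyldimethylsilyl)oxy]-14-methyl-13-[(triethylsilyl)oxy]octadec-1-ene | CCCC[C@H](C)[C@H](O[Si](CC)(CC)CC)C[C@H](O[Si](C)(C)C(C)(C)C)CCC[C@H](O[Si](C)(C)C(C)(C)C)C[C@@H](O[Si](C)(C)C(C)(C)C)C[C@@H](O[Si](C)(C)C(C)(C)C)C=C | intermediate
36 | (S)-epichlorohydrin [(2S)-2-(chloromethyl)oxirane] | ClC[C@@H]1CO1 | starting material
37 | (2S)-1-chloropent-4-en-2-ol | ClC[C@@H](O)CC=C | intermediate
38 | (2S,4E,6R,8R,10S,14R,16R,17S)-6,8,10,14-tetrakis[(tert-butyldimethylsilyl)oxy]-1-chloro-17-methyl-16-[(triethylsilyl)oxy]henicos-4-en-2-ol (C20–C40) | CCCC[C@H](C)[C@H](O[Si](CC)(CC)CC)C[C@H](O[Si](C)(C)C(C)(C)C)CCC[C@H](O[Si](C)(C)C(C)(C)C)C[C@@H](O[Si](C)(C)C(C)(C)C)C[C@@H](O[Si](C)(C)C(C)(C)C)/C=C/C[C@H](O)CCl | intermediate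
39 | (2S,6S,8S,10S,14R,16R,17S)-6,8,10,14-tetrakis[(tert-butyldimethylsilyl)oxy]-1-chloro-17-methyl-16-[(triethylsilyl)oxy]henicosan-2-ol | CCCC[C@H](C)[C@H](O[Si](CC)(CC)CC)C[C@H](O[Si](C)(C)C(C)(C)C)CCC[C@H](O[Si](C)(C)C(C)(C)C)C[C@@H](O[Si](C)(C)C(C)(C)C)C[C@@H](O[Si](C)(C)C(C)(C)C)CCC[C@H](O)CCl | intermediate
40 | (2S)-2-{(4S,6S,8S,12R,14R,15S)-4,6,8,12-tetrakis[(tert-butyldimethylsilyl)oxy]-15-methyl-14-[(triethylsilyl)oxy]nonadecyl}oxirane | CCCC[C@H](C)[C@H](O[Si](CC)(CC)CC)C[C@H](O[Si](C)(C)C(C)(C)C)CCC[C@H](O[Si](C)(C)C(C)(C)C)C[C@@H](O[Si](C)(C)C(C)(C)C)C[C@@H](O[Si](C)(C)C(C)(C)C)CCC[C@H]1CO1 | intermediate (not isolated)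
41 | (2S,6S,8S,10S,14R,16R,17S)-1-(1,3-dithian-2-yl)-6,8,10,14-tetrakis[(tert-butyldimethylsilyl)oxy]-17-methyl-16-[(triethylsilyl)oxy]henicosan-2-ol | CCCC[C@H](C)[C@H](O[Si](CC)(CC)CC)C[C@H](O[Si](C)(C)C(C)(C)C)CCC[C@H](O[Si](C)(C)C(C)(C)C)C[C@@H](O[Si](C)(C)C(C)(C)C)C[C@@H](O[Si](C)(C)C(C)(C)C)CCC[C@H](O)CC1SCCCS1 | intermediate
42 | C19–C40 dithiane: 2-{(2S,6S,8R,10S,14R,16R,17S)-2,6,8,10,14-pentakis[(tert-butyldimethylsilyl)oxy]-17-methyl-16-[(triethylsilyl)oxy]henicosyl}-1,3-dithiane | CCCC[C@H](C)[C@H](O[Si](CC)(CC)CC)C[C@H](O[Si](C)(C)C(C)(C)C)CCC[C@H](O[Si](C)(C)C(C)(C)C)C[C@@H](O[Si](C)(C)C(C)(C)C)C[C@@H](O[Si](C)(C)C(C)(C)C)CCC[C@H](O[Si](C)(C)C(C)(C)C)CC1SCCCS1 | intermediate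
43 | 2-lithio derivative of 13 (lithium on C15) | [Li]C1(SCCCS1)C[C@H](O[Si](C)(C)C(C)(C)C)CCC[C@@H]1C[C@H](CCO[Si](CC)(CC)CC)OC(C)(C)O1 | intermediate (not isolated)
44 | C5–C18 epoxide: 2-{[(2R)-oxiran-2-yl]methyl}-2-[(2R)-2-[(tert-butyldimethylsilyl)oxy]-5-[(4R,6S)-2,2-dimethyl-6-{2-[(triethylsilyl)oxy]ethyl}-1,3-dioxan-4-yl]pentyl]-1,3-dithiane | C1O[C@@H]1CC1(SCCCS1)C[C@H](O[Si](C)(C)C(C)(C)C)CCC[C@@H]1C[C@H](CCO[Si](CC)(CC)CC)OC(C)(C)O1 | intermediate (not isolated)
45 | 2-lithio derivative of 42 (lithium on C19) | CCCC[C@H](C)[C@H](O[Si](CC)(CC)CC)C[C@H](O[Si](C)(C)C(C)(C)C)CCC[C@H](O[Si](C)(C)C(C)(C)C)C[C@@H](O[Si](C)(C)C(C)(C)C)C[C@@H](O[Si](C)(C)C(C)(C)C)CCC[C@H](O[Si](C)(C)C(C)(C)C)CC1([Li])SCCCS1 | intermediate (not isolated)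
46 | C5–C40 chain, (7S,9R,13R,17R,21S,25S,27R,29S,33R,35R,36S): 17-hydroxy; C15 and C19 each a 1,3-dithiane-2,2-diyl carbon; 13,21,25,27,29,33-hexakis(OTBS); 5,35-bis(OTES); 7,9-O-isopropylidene; 36-methyl | CCCC[C@H](C)[C@H](O[Si](CC)(CC)CC)C[C@H](O[Si](C)(C)C(C)(C)C)CCC[C@H](O[Si](C)(C)C(C)(C)C)C[C@@H](O[Si](C)(C)C(C)(C)C)C[C@@H](O[Si](C)(C)C(C)(C)C)CCC[C@H](O[Si](C)(C)C(C)(C)C)CC1(SCCCS1)C[C@H](O)CC1(SCCCS1)C[C@H](O[Si](C)(C)C(C)(C)C)CCC[C@@H]1C[C@H](CCO[Si](CC)(CC)CC)OC(C)(C)O1 | intermediate
47 | 17-O-TBS ether of 46, (7S,9R,13R,17R,21S,25S,27R,29S,33R,35R,36S): 13,17,21,25,27,29,33-heptakis(OTBS) | CCCC[C@H](C)[C@H](O[Si](CC)(CC)CC)C[C@H](O[Si](C)(C)C(C)(C)C)CCC[C@H](O[Si](C)(C)C(C)(C)C)C[C@@H](O[Si](C)(C)C(C)(C)C)C[C@@H](O[Si](C)(C)C(C)(C)C)CCC[C@H](O[Si](C)(C)C(C)(C)C)CC1(SCCCS1)C[C@H](O[Si](C)(C)C(C)(C)C)CC1(SCCCS1)C[C@H](O[Si](C)(C)C(C)(C)C)CCC[C@@H]1C[C@H](CCO[Si](CC)(CC)CC)OC(C)(C)O1 | intermediate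
48 | C5–C40 chain, (7S,9R,13R,17R,21R,25S,27S,29S,33R,35R,36S): 13,17,21,25,27,29,33-heptakis(OTBS); 5,35-bis(OTES); 7,9-O-isopropylidene; 36-methyl; C15 and C19 methylene | CCCC[C@H](C)[C@H](O[Si](CC)(CC)CC)C[C@H](O[Si](C)(C)C(C)(C)C)CCC[C@H](O[Si](C)(C)C(C)(C)C)C[C@@H](O[Si](C)(C)C(C)(C)C)C[C@@H](O[Si](C)(C)C(C)(C)C)CCC[C@H](O[Si](C)(C)C(C)(C)C)CCC[C@H](O[Si](C)(C)C(C)(C)C)CCC[C@H](O[Si](C)(C)C(C)(C)C)CCC[C@@H]1C[C@H](CCO[Si](CC)(CC)CC)OC(C)(C)O1 | intermediate
49 | C5–C40 5,35-diol, (7S,9R,13R,17R,21R,25S,27S,29S,33R,35R,36S): 13,17,21,25,27,29,33-heptakis(OTBS); 7,9-O-isopropylidene; 36-methyl | CCCC[C@H](C)[C@H](O)C[C@H](O[Si](C)(C)C(C)(C)C)CCC[C@H](O[Si](C)(C)C(C)(C)C)C[C@@H](O[Si](C)(C)C(C)(C)C)C[C@@H](O[Si](C)(C)C(C)(C)C)CCC[C@H](O[Si](C)(C)C(C)(C)C)CCC[C@H](O[Si](C)(C)C(C)(C)C)CCC[C@H](O[Si](C)(C)C(C)(C)C)CCC[C@@H]1C[C@H](CCO)OC(C)(C)O1 | intermediate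
50 | C5 aldehyde of 49 with free 35-hydroxyl, (7R,9R,13R,17R,21R,25S,27S,29S,33R,35R,36S) | CCCC[C@H](C)[C@H](O)C[C@H](O[Si](C)(C)C(C)(C)C)CCC[C@H](O[Si](C)(C)C(C)(C)C)C[C@@H](O[Si](C)(C)C(C)(C)C)C[C@@H](O[Si](C)(C)C(C)(C)C)CCC[C@H](O[Si](C)(C)C(C)(C)C)CCC[C@H](O[Si](C)(C)C(C)(C)C)CCC[C@H](O[Si](C)(C)C(C)(C)C)CCC[C@@H]1C[C@H](CC=O)OC(C)(C)O1 | intermediate
51 | C4–C40 chain with C4=C5 terminal alkene and free 35-hydroxyl, (7S,9R,13R,17R,21R,25S,27S,29S,33R,35R,36S): 13,17,21,25,27,29,33-heptakis(OTBS); 7,9-O-isopropylidene | CCCC[C@H](C)[C@H](O)C[C@H](O[Si](C)(C)C(C)(C)C)CCC[C@H](O[Si](C)(C)C(C)(C)C)C[C@@H](O[Si](C)(C)C(C)(C)C)C[C@@H](O[Si](C)(C)C(C)(C)C)CCC[C@H](O[Si](C)(C)C(C)(C)C)CCC[C@H](O[Si](C)(C)C(C)(C)C)CCC[C@H](O[Si](C)(C)C(C)(C)C)CCC[C@@H]1C[C@H](CC=C)OC(C)(C)O1 | intermediate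
52 | but-2-ynoic acid | CC#CC(=O)O | starting material
53 | (2Z)-3-iodobut-2-enoic acid | C/C(I)=C/C(=O)O | intermediate
54 | (2Z)-3-iodobut-2-enoic 2,4,6-trichlorobenzoic anhydride | C/C(I)=C/C(=O)OC(=O)c1c(Cl)cc(Cl)cc1Cl | intermediate (not isolated)
55 | O35-[(2Z)-3-iodobut-2-enoyl] ester of 51, (7S,9R,13R,17R,21R,25S,27S,29S,33R,35R,36S) | CCCC[C@H](C)[C@H](OC(=O)/C=C(/C)I)C[C@H](O[Si](C)(C)C(C)(C)C)CCC[C@H](O[Si](C)(C)C(C)(C)C)C[C@@H](O[Si](C)(C)C(C)(C)C)C[C@@H](O[Si](C)(C)C(C)(C)C)CCC[C@H](O[Si](C)(C)C(C)(C)C)CCC[C@H](O[Si](C)(C)C(C)(C)C)CCC[C@H](O[Si](C)(C)C(C)(C)C)CCC[C@@H]1C[C@H](CC=C)OC(C)(C)O1 | intermediate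
56 | C4-(9-borabicyclo[3.3.1]nonan-9-yl) derivative of 55 (B-alkyl borane) | CCCC[C@H](C)[C@H](OC(=O)/C=C(/C)I)C[C@H](O[Si](C)(C)C(C)(C)C)CCC[C@H](O[Si](C)(C)C(C)(C)C)C[C@@H](O[Si](C)(C)C(C)(C)C)C[C@@H](O[Si](C)(C)C(C)(C)C)CCC[C@H](O[Si](C)(C)C(C)(C)C)CCC[C@H](O[Si](C)(C)C(C)(C)C)CCC[C@H](O[Si](C)(C)C(C)(C)C)CCC[C@@H]1C[C@H](CCCB2C3CCCC2CCC3)OC(C)(C)O1 | intermediate (not isolated)
57 | protected macrolactone, (2Z,7S,9R,13R,17R,21R,25S,27S,29S,33R,35R,36S): 36-membered lactone with 13,17,21,25,27,29,33-heptakis(OTBS) and 7,9-O-isopropylidene | CCCC[C@H](C)[C@H]1C[C@H](O[Si](C)(C)C(C)(C)C)CCC[C@H](O[Si](C)(C)C(C)(C)C)C[C@@H](O[Si](C)(C)C(C)(C)C)C[C@@H](O[Si](C)(C)C(C)(C)C)CCC[C@H](O[Si](C)(C)C(C)(C)C)CCC[C@H](O[Si](C)(C)C(C)(C)C)CCC[C@H](O[Si](C)(C)C(C)(C)C)CCC[C@@H]2C[C@H](CCC/C(C)=C\C(=O)O1)OC(C)(C)O2 | intermediate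
58 | target: (2Z,7S,9R,13S,17R,21R,25S,27S,29S,33R,35R)-35-[(2S)-hexan-2-yl]-7,9,13,17,21,25,27,29,33-nonahydroxy-3-methyl 36-membered macrolactone (CNP0126363.4) | CCCC[C@H](C)[C@H]1C[C@H](O)CCC[C@H](O)C[C@@H](O)C[C@@H](O)CCC[C@H](O)CCC[C@H](O)CCC[C@H](O)CCC[C@@H](O)C[C@@H](O)CCC/C(C)=C\C(=O)O1 | target

## Step count, longest linear sequence and least certain steps

Total: 40 steps. Longest linear sequence: 26 steps, from 19 to 58 (steps 13–25, 27–36 and 38–40).

Step 31 (key step).
- What may go wrong: incomplete lithiation of the 2-alkyl dithianes or decay of their anions; attack of the first anion on chloride instead of the epoxide, which would deliver the C17 epimer; and slow opening of the hindered epoxide 44 by the large anion 45, with proton transfer quenching the more precious partner.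
- Fallback: it sets out from 42 and 36 and returns at 46, with the roles reversed. Lithiated 42 (45) is treated with an excess of the cheap (S)-epichlorohydrin 36 and warmed, and the resulting C17–C40 epoxide F1 is isolated and purified. It is then opened at C16 by an excess of lithiated 13 (43) to give 46. The large fragment is thus committed in the easy step and the smaller anion, used in excess, performs the difficult opening; (S)-epichlorohydrin with this order gives the same sense at C17.

Step 39.
- What may go wrong: oligomerisation competing with closure of the 36-membered ring, protodeboronation or β-hydride elimination of the alkylpalladium species, and base-induced loss of HI or Z/E isomerisation of the iodoenoate.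
- Fallback: it sets out from 51 and returns at 57. Hydroboration of 51 with 9-BBN-H and intermolecular coupling at normal concentration with methyl (2Z)-3-iodobut-2-enoate F2 (from 53 and trimethylsilyldiazomethane in methanol) would give the seco hydroxy ester F3. Hydrolysis with Me3SnOH would give the seco acid F4, and macrolactonisation with 2-methyl-6-nitrobenzoic anhydride and DMAP at high dilution would give 57.

Step 27.
- What may go wrong: sluggish metathesis at the hindered allylic silyl ether, so that homodimerisation of 37 and double-bond migration dominate.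
- Fallback: it sets out from 32 and returns at epoxide 40, which then takes lithiated 9 as in step 29. K2CO3 in methanol closes 32 to 33, which is isolated. CuI-catalysed opening with but-3-enylmagnesium bromide gives the C20–C40 alkenol F5, and silylation gives its silyl ether F6. Epoxidation with mCPBA gives the C21-epimeric epoxide mixture F7. Hydrolytic kinetic resolution with (S,S)-(salen)Co(OAc), the complex that leaves (S)-alkyl oxiranes unreacted, removes the 21R epimer as the diol F8 and leaves 40.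

Step 34.
- What may go wrong: incomplete cleavage of the hindered O35 silyl ether, or concurrent loss of secondary tert-butyldimethylsilyl groups, after which the oxidation and acylation would no longer be selective.
- Fallback: it sets out from 48 and returns at 51. Swern conditions convert the primary triethylsilyl ether of 48 directly into the C5 aldehyde F9 and leave the secondary silyl ethers in place. Wittig methylenation gives the terminal alkene F10, and the single remaining triethylsilyl ether is then cleaved with HF·pyridine/pyridine to give 51. No diol and no selective oxidation are needed.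

Step 40.
- What may go wrong: acyl migration with ring contraction towards O33, and incomplete unmasking giving mixtures because acetonide hydrolysis and desilylation run at different rates.
- Fallback: it sets out from 57 and returns at 58 in two stages. Buffered HF·pyridine in THF/pyridine removes the seven silyl ethers and gives the 7,9-O-isopropylidene macrolide F11, which can be purified. The acetonide is then hydrolysed with 80% aqueous acetic acid to give 58.

## Further compounds

F1 | step 31 | C17–C40 epoxide: 2-{[(2S)-oxiran-2-yl]methyl}-2-{(2S,6S,8R,10S,14R,16R,17S)-2,6,8,10,14-pentakis[(tert-butyldimethylsilyl)oxy]-17-methyl-16-[(triethylsilyl)oxy]henicosyl}-1,3-dithiane | CCCC[C@H](C)[C@H](O[Si](CC)(CC)CC)C[C@H](O[Si](C)(C)C(C)(C)C)CCC[C@H](O[Si](C)(C)C(C)(C)C)C[C@@H](O[Si](C)(C)C(C)(C)C)C[C@@H](O[Si](C)(C)C(C)(C)C)CCC[C@H](O[Si](C)(C)C(C)(C)C)CC1(SCCCS1)C[C@H]1CO1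
F2 | step 39 | methyl (2Z)-3-iodobut-2-enoate | COC(=O)/C=C(/C)I
F3 | step 39 | seco hydroxy ester: methyl (2Z)-enoate of the C1–C40 chain with free 35-hydroxyl, 13,17,21,25,27,29,33-heptakis(OTBS), 7,9-O-isopropylidene | CCCC[C@H](C)[C@H](O)C[C@H](O[Si](C)(C)C(C)(C)C)CCC[C@H](O[Si](C)(C)C(C)(C)C)C[C@@H](O[Si](C)(C)C(C)(C)C)C[C@@H](O[Si](C)(C)C(C)(C)C)CCC[C@H](O[Si](C)(C)C(C)(C)C)CCC[C@H](O[Si](C)(C)C(C)(C)C)CCC[C@H](O[Si](C)(C)C(C)(C)C)CCC[C@@H]1C[C@H](CCC/C(C)=C\C(=O)OC)OC(C)(C)O1
F4 | step 39 | seco acid: (2Z)-enoic acid of the C1–C40 chain with free 35-hydroxyl, 13,17,21,25,27,29,33-heptakis(OTBS), 7,9-O-isopropylidene | CCCC[C@H](C)[C@H](O)C[C@H](O[Si](C)(C)C(C)(C)C)CCC[C@H](O[Si](C)(C)C(C)(C)C)C[C@@H](O[Si](C)(C)C(C)(C)C)C[C@@H](O[Si](C)(C)C(C)(C)C)CCC[C@H](O[Si](C)(C)C(C)(C)C)CCC[C@H](O[Si](C)(C)C(C)(C)C)CCC[C@H](O[Si](C)(C)C(C)(C)C)CCC[C@@H]1C[C@H](CCC/C(C)=C\C(=O)O)OC(C)(C)O1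
F5 | step 27 | C20–C40 alkenol: 25-hydroxy, 27,29,33-tris(OTBS), 35-OTES, C20=C21 terminal alkene | CCCC[C@H](C)[C@H](O[Si](CC)(CC)CC)C[C@H](O[Si](C)(C)C(C)(C)C)CCC[C@H](O[Si](C)(C)C(C)(C)C)C[C@@H](O[Si](C)(C)C(C)(C)C)C[C@@H](O)CCCC=C
F6 | step 27 | 25-O-TBS ether of F5 | CCCC[C@H](C)[C@H](O[Si](CC)(CC)CC)C[C@H](O[Si](C)(C)C(C)(C)C)CCC[C@H](O[Si](C)(C)C(C)(C)C)C[C@@H](O[Si](C)(C)C(C)(C)C)C[C@@H](O[Si](C)(C)C(C)(C)C)CCCC=C
F7 | step 27 | C20–C21 epoxide of F6, both C21 epimers | CCCC[C@H](C)[C@H](O[Si](CC)(CC)CC)C[C@H](O[Si](C)(C)C(C)(C)C)CCC[C@H](O[Si](C)(C)C(C)(C)C)C[C@@H](O[Si](C)(C)C(C)(C)C)C[C@@H](O[Si](C)(C)C(C)(C)C)CCCC1CO1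
F8 | step 27 | (21R)-20,21-diol from the unwanted epoxide epimer | CCCC[C@H](C)[C@H](O[Si](CC)(CC)CC)C[C@H](O[Si](C)(C)C(C)(C)C)CCC[C@H](O[Si](C)(C)C(C)(C)C)C[C@@H](O[Si](C)(C)C(C)(C)C)C[C@@H](O[Si](C)(C)C(C)(C)C)CCC[C@@H](O)CO
F9 | step 34 | C5 aldehyde with 35-OTES, 13,17,21,25,27,29,33-heptakis(OTBS), 7,9-O-isopropylidene | CCCC[C@H](C)[C@H](O[Si](CC)(CC)CC)C[C@H](O[Si](C)(C)C(C)(C)C)CCC[C@H](O[Si](C)(C)C(C)(C)C)C[C@@H](O[Si](C)(C)C(C)(C)C)C[C@@H](O[Si](C)(C)C(C)(C)C)CCC[C@H](O[Si](C)(C)C(C)(C)C)CCC[C@H](O[Si](C)(C)C(C)(C)C)CCC[C@H](O[Si](C)(C)C(C)(C)C)CCC[C@@H]1C[C@H](CC=O)OC(C)(C)O1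
F10 | step 34 | C4–C40 terminal alkene with 35-OTES, 13,17,21,25,27,29,33-heptakis(OTBS), 7,9-O-isopropylidene | CCCC[C@H](C)[C@H](O[Si](CC)(CC)CC)C[C@H](O[Si](C)(C)C(C)(C)C)CCC[C@H](O[Si](C)(C)C(C)(C)C)C[C@@H](O[Si](C)(C)C(C)(C)C)C[C@@H](O[Si](C)(C)C(C)(C)C)CCC[C@H](O[Si](C)(C)C(C)(C)C)CCC[C@H](O[Si](C)(C)C(C)(C)C)CCC[C@H](O[Si](C)(C)C(C)(C)C)CCC[C@@H]1C[C@H](CC=C)OC(C)(C)O1
F11 | step 40 | 7,9-O-isopropylidene derivative of the target (13,17,21,25,27,29,33-heptaol) | CCCC[C@H](C)[C@H]1C[C@H](O)CCC[C@H](O)C[C@@H](O)C[C@@H](O)CCC[C@H](O)CCC[C@H](O)CCC[C@H](O)CCC[C@@H]2C[C@H](CCC/C(C)=C\C(=O)O1)OC(C)(C)O2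
A1 | alternative 1 | ester-linked bis(methylalkyne): O35 ester of the C1–C11 acid (C11≡C–CH3) with the C12–C40 alcohol (C12≡C–CH3), nonakis-TBS | CCCC[C@H](C)[C@H](OC(=O)/C=C(/C)CCC[C@H](O[Si](C)(C)C(C)(C)C)C[C@H](O[Si](C)(C)C(C)(C)C)CC#CC)C[C@H](O[Si](C)(C)C(C)(C)C)CCC[C@H](O[Si](C)(C)C(C)(C)C)C[C@@H](O[Si](C)(C)C(C)(C)C)C[C@@H](O[Si](C)(C)C(C)(C)C)CCC[C@H](O[Si](C)(C)C(C)(C)C)CCC[C@H](O[Si](C)(C)C(C)(C)C)CCC[C@H](O[Si](C)(C)C(C)(C)C)C#CC
A2 | alternative 1 | nonakis-TBS 11,12-didehydro macrolactone | CCCC[C@H](C)[C@H]1C[C@H](O[Si](C)(C)C(C)(C)C)CCC[C@H](O[Si](C)(C)C(C)(C)C)C[C@@H](O[Si](C)(C)C(C)(C)C)C[C@@H](O[Si](C)(C)C(C)(C)C)CCC[C@H](O[Si](C)(C)C(C)(C)C)CCC[C@H](O[Si](C)(C)C(C)(C)C)CCC[C@H](O[Si](C)(C)C(C)(C)C)C#CC[C@@H](O[Si](C)(C)C(C)(C)C)C[C@@H](O[Si](C)(C)C(C)(C)C)CCC/C(C)=C\C(=O)O1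
A3 | alternative 1 | but-2-yne | CC#CC
A4 | alternative 1 | Mo(≡CC6H4OMe-4)(OSiPh3)3 | COc1ccc(cc1)C#[Mo](O[Si](c1ccccc1)(c1ccccc1)c1ccccc1)(O[Si](c1ccccc1)(c1ccccc1)c1ccccc1)O[Si](c1ccccc1)(c1ccccc1)c1ccccc1
A5 | alternative 2 | pentane-1,5-diol | OCCCCCO
A6 | alternative 2 | allyl acetate | C=CCOC(C)=O
A7 | alternative 2 | (4R,8R)-undeca-1,10-diene-4,8-diol | C=CC[C@H](O)CCC[C@@H](O)CC=C
A8 | alternative 3 | allenylboronic acid pinacol ester | C=C=CB1OC(C)(C)C(C)(C)O1
A9 | alternative 3 | C25–C40 aldehyde (35-OPMB, 27,29,33-tris-OTBS) | CCCC[C@H](C)[C@H](OCc1ccc(OC)cc1)C[C@H](O[Si](C)(C)C(C)(C)C)CCC[C@H](O[Si](C)(C)C(C)(C)C)C[C@@H](O[Si](C)(C)C(C)(C)C)CC=O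
A10 | alternative 3 | C1–C21 aldehyde (methyl (2Z)-enoate, 7,9,13,17-tetrakis-OTBS) | O=CCCC[C@H](O[Si](C)(C)C(C)(C)C)CCC[C@H](O[Si](C)(C)C(C)(C)C)CCC[C@@H](O[Si](C)(C)C(C)(C)C)C[C@@H](O[Si](C)(C)C(C)(C)C)CCC/C(C)=C\C(=O)OC
A11 | alternative 3 | C1–C40 (E)-23-ene-21,25-anti-diol | CCCC[C@H](C)[C@H](OCc1ccc(OC)cc1)C[C@H](O[Si](C)(C)C(C)(C)C)CCC[C@H](O[Si](C)(C)C(C)(C)C)C[C@@H](O[Si](C)(C)C(C)(C)C)C[C@@H](O)/C=C/C[C@H](O)CCC[C@H](O[Si](C)(C)C(C)(C)C)CCC[C@H](O[Si](C)(C)C(C)(C)C)CCC[C@@H](O[Si](C)(C)C(C)(C)C)C[C@@H](O[Si](C)(C)C(C)(C)C)CCC/C(C)=C\C(=O)OC
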